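**Plan**

1. Retrosynthesis (indane numbering: C1 = benzylidene carbon, C2, C3, fusion carbons C3a and C7a of the resorcinol ring, ring A): the six O–CH3 bonds are cut first, then the ring bond C1–C7a, then the exocyclic C1=CH(aryl) unit back to an aryl alkyne, then the C2–aryl and C3–aryl bonds back to 5,7-dimethoxycoumarin.
2. The C1–C7a bond is not made by cyclisation. A boron atom is placed between C7a and C1, so the ring is first closed one atom too large, as a six-membered aryl(alkenyl)boronate ring. It contracts to the indane ring by 1,2-migration of C7a from boron to C1 (Zweifel sequence), which forms the ring and the exocyclic alkene in one operation.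
3. Feature that allows this: C1 is an sp2 carbon bearing both the aromatic carbon C7a of ring A and the exocyclic CH(aryl) carbon, which is exactly the aryl–alkenyl junction that an aryl-to-alkenyl boronate shift produces. C7a is meta to both oxygens of ring A, so it needs a pre-set handle in any case.
4. Forward order: the lactone ring of the coumarin is a temporary ring that holds C2 and C3 trans; its carbonyl carbon becomes C1 and its ring oxygen marks C7a (O → OTf → Br → Li). Chain extension gives the aryl alkyne, borylcupration the alkenyl boronate, then borate ring closure and contraction, then demethylation.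
5. Stereochemistry: C3 from the rhodium/(S)-SEGPHOS 1,4-addition; C2 from substrate and thermodynamic control in the lactone (trans); the Z alkene from syn-borylcupration followed by anti-iodination/anti-deboronation.

Key step: step 9

Remark: the SMILES is read as the (1Z,2S,3S) isomer (alkene 4-hydroxyphenyl on the side of C7a, ring aryl groups trans); the sense of induction in step 1 is assigned by analogy, and the ligand antipode would be used if it proved opposite.

**Route**

Step 1
Reactants: 1 5,7-dimethoxycoumarin; 2 (4-methoxyphenyl)boronic acid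
Product: 3 (4S)-5,7-dimethoxy-4-(4-methoxyphenyl)-3,4-dihydro-2H-chromen-2-one
Conditions: Rh(acac)(C2H4)2 (3 mol %), (S)-SEGPHOS [(S)-5,5'-bis(diphenylphosphino)-4,4'-bi-1,3-benzodioxole] (3.3 mol %), 2 (3 equiv), 1,4-dioxane/H2O 10:1, 60 °C
Reagents that add atoms: none
Why: Hayashi–Miyaura rhodium-catalysed asymmetric 1,4-addition of an arylboronic acid to a coumarin, where insertion of the C3=C4 bond into the aryl–rhodium bond on one enantioface sets C4 (the later indane C3), the (S)-ligand being chosen because the (R)-ligand is known to give (R)-4-arylchroman-2-ones of the same priority pattern.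

Step 2
Reactants: 3 (4S)-5,7-dimethoxy-4-(4-methoxyphenyl)-3,4-dihydro-2H-chromen-2-one; 4 1-bromo-3,5-dimethoxybenzene
Product: 7 (3S,4S)-3-(3,5-dimethoxyphenyl)-5,7-dimethoxy-4-(4-methoxyphenyl)-3,4-dihydro-2H-chromen-2-one, via lithium enolate 5 (not isolated), via chlorozinc enolate 6 (not isolated)
Conditions: LiN(SiMe3)2, THF, −78 °C; ZnCl2, −78 °C → rt; 4, Pd(dba)2 (3 mol %), P(t-Bu)3 (3 mol %), rt → 50 °C; then DBU (cat.), CH2Cl2, rt
Reagents that add atoms: none
Why: Palladium-catalysed α-arylation of a zinc ester enolate (the mild zinc enolate is meant to avoid ketene-forming fragmentation of the aryl ester), in which the aryl group should be delivered anti to the pseudo-axial C4 aryl group and the acidic C3–H lets DBU equilibrate any cis isomer, so the trans lactone is expected under substrate and thermodynamic control.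

Step 3
Reactants: 7 (3S,4S)-3-(3,5-dimethoxyphenyl)-5,7-dimethoxy-4-(4-methoxyphenyl)-3,4-dihydro-2H-chromen-2-one
Product: 9 2-[(1S,2S)-2-(3,5-dimethoxyphenyl)-3-[methoxy(methyl)amino]-1-(4-methoxyphenyl)-3-oxopropyl]-3,5-dimethoxyphenyl trifluoromethanesulfonate, via phenol amide 8 (not isolated)
Conditions: MeNH(OMe)·HCl, AlMe3, CH2Cl2, 0 °C → rt; aqueous potassium sodium tartrate; crude phenol: PhNTf2, Et3N, DMAP (cat.), CH2Cl2, 0 °C → rt
Reagents that add atoms: N,O-dimethylhydroxylamine hydrochloride (CNOC.Cl); N-phenylbis(trifluoromethanesulfonimide) (O=S(=O)(N(c1ccccc1)S(=O)(=O)C(F)(F)F)C(F)(F)F)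
Why: Weinreb aminolysis of the aryl lactone with the weakly basic aluminium amide should open the temporary ring without epimerising C2, and the freed phenol oxygen on the future C7a is triflated at once by sulfonyl transfer from PhNTf2 before it can re-lactonise; no stereocentre is formed or touched.

Step 4
Reactants: 9 2-[(1S,2S)-2-(3,5-dimethoxyphenyl)-3-[methoxy(methyl)amino]-1-(4-methoxyphenyl)-3-oxopropyl]-3,5-dimethoxyphenyl trifluoromethanesulfonate
Product: 10 (2S,3S)-3-(2-bromo-4,6-dimethoxyphenyl)-2-(3,5-dimethoxyphenyl)-N-methoxy-3-(4-methoxyphenyl)-N-methylpropanamide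
Conditions: Pd2(dba)3 (2 mol %), t-BuBrettPhos [2-(di-tert-butylphosphino)-3,6-dimethoxy-2',4',6'-triisopropylbiphenyl] (5 mol %), KBr, KF, 1,4-dioxane, 130 °C
Reagents that add atoms: potassium bromide ([K+].[Br-])
Why: Palladium-catalysed conversion of an aryl triflate into the aryl bromide (oxidative addition to zerovalent palladium, triflate/bromide exchange, C–Br reductive elimination from the bulky biarylphosphine complex), used because C7a is meta to both methoxy groups and cannot be brominated electrophilically; the weakly basic medium should leave the α-aryl amide centre intact.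

Step 5
Reactants: 10 (2S,3S)-3-(2-bromo-4,6-dimethoxyphenyl)-2-(3,5-dimethoxyphenyl)-N-methoxy-3-(4-methoxyphenyl)-N-methylpropanamide
Product: 11 (2S,3S)-3-(2-bromo-4,6-dimethoxyphenyl)-2-(3,5-dimethoxyphenyl)-3-(4-methoxyphenyl)propanal
Conditions: i-Bu2AlH, THF, −78 °C; aqueous potassium sodium tartrate, 0 °C; used crude
Reagents that add atoms: none
Why: Weinreb amide reduction, in which the chelated tetrahedral aluminate should stop the hydride addition at the aldehyde level; the α-aryl aldehyde is carried on cold and unpurified to keep C2 from epimerising.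

Step 6
Reactants: 11 (2S,3S)-3-(2-bromo-4,6-dimethoxyphenyl)-2-(3,5-dimethoxyphenyl)-3-(4-methoxyphenyl)propanal
Product: 12 1-bromo-2-[(1S,2R)-2-(3,5-dimethoxyphenyl)-1-(4-methoxyphenyl)but-3-yn-1-yl]-3,5-dimethoxybenzene
Conditions: Me3SiCHN2, n-BuLi, THF, −78 °C; then 11, −78 °C → rt
Reagents that add atoms: (trimethylsilyl)diazomethane (C[Si](C)(C)C=[N+]=[N-])
Why: Colvin homologation (addition of the lithiated silyl diazomethane, Peterson-type elimination, loss of N2 and 1,2-hydride shift) should turn the aldehyde into the terminal alkyne at low temperature without a base strong enough to enolise it, so C2 keeps its configuration (the descriptor changes to R only through the priority rules).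

Step 7
Reactants: 12 1-bromo-2-[(1S,2R)-2-(3,5-dimethoxyphenyl)-1-(4-methoxyphenyl)but-3-yn-1-yl]-3,5-dimethoxybenzene; 13 1-iodo-4-methoxybenzene
Product: 14 1-bromo-2-[(1S,2S)-2-(3,5-dimethoxyphenyl)-1,4-bis(4-methoxyphenyl)but-3-yn-1-yl]-3,5-dimethoxybenzene
Conditions: PdCl2(PPh3)2 (2 mol %), CuI (4 mol %), Et3N, THF, rt
Reagents that add atoms: none
Why: Sonogashira coupling, in which oxidative addition at room temperature should occur only at the aryl iodide, the hindered and electron-rich aryl bromide of 12 staying untouched.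

Step 8
Reactants: 14 1-bromo-2-[(1S,2S)-2-(3,5-dimethoxyphenyl)-1,4-bis(4-methoxyphenyl)but-3-yn-1-yl]-3,5-dimethoxybenzene
Product: 15 2-[(1Z,3R,4S)-4-(2-bromo-4,6-dimethoxyphenyl)-3-(3,5-dimethoxyphenyl)-1,4-bis(4-methoxyphenyl)but-1-en-2-yl]-4,4,5,5-tetramethyl-1,3,2-dioxaborolane
Conditions: CuCl (5 mol %), P(p-tolyl)3 (6 mol %), NaOt-Bu (10 mol %), B2pin2, MeOH (2 equiv), THF, rt
Reagents that add atoms: bis(pinacolato)diboron (CC1(C)OB(OC1(C)C)B1OC(C)(C)C(C)(C)O1)
Why: Copper-catalysed syn-borylcupration/protonation of an aryl alkyl alkyne (formal hydroboration) should place copper on the aryl-bearing carbon and boron on the distal carbon (the later C1), and protonation with retention gives the alkenyl boronate with boron and hydrogen cis.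

Step 9
Reactants: 15 2-[(1Z,3R,4S)-4-(2-bromo-4,6-dimethoxyphenyl)-3-(3,5-dimethoxyphenyl)-1,4-bis(4-methoxyphenyl)but-1-en-2-yl]-4,4,5,5-tetramethyl-1,3,2-dioxaborolane
Product: 19 (1Z,2S,3S)-2-(3,5-dimethoxyphenyl)-4,6-dimethoxy-3-(4-methoxyphenyl)-1-[(4-methoxyphenyl)methylidene]-2,3-dihydro-1H-indene, via aryllithium 16 (not isolated), via cyclic boronate complex 17 (not isolated), via iodo boronic ester 18 (not isolated)
Conditions: t-BuLi (2.1 equiv), THF/Et2O, −95 °C; I2 (1.2 equiv), THF, −78 °C; NaOMe (3 equiv), MeOH, −78 °C → rt, dark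
Reagents that add atoms: none
Why: Proposed new method: bromine–lithium exchange gives aryllithium 16, whose carbanion at C7a adds to the tethered boronic ester to form the six-membered cyclic aryl(alkenyl)boronate complex 17 (ring atoms B, C1, C2, C3, C3a, C7a); iodine then adds to the boronate-activated exocyclic alkene and C7a migrates from boron to C1 anti to the new C–I bond (1,2-metallate shift), which contracts the six-membered borate ring to the five-membered carbocycle 18, and methoxide finally induces anti-elimination of boron and iodide. The closest known reaction types are the Zweifel olefination of aryl(alkenyl) pinacol boronate complexes (I2 then NaOMe, intermolecular) and the electrophile-induced ring contraction of cyclic alkenyl boronate complexes to smaller carbocycles. The borate ring closes by attack of the C7a carbanion on boron (a 6-exo closure with respect to the alkene, which stays outside the ring), and the indane ring closes by the suprafacial 1,2-shift of C7a onto C1, not by a cyclisation at carbon. No stereocentre is created that survives: C2 and C3 are spectators, the two centres of 18 are lost on elimination, and the alkene geometry is dictated by the anti-addition/anti-elimination course, which inverts the boronate geometry so that the 4-methoxyphenyl group, trans to boron in 15, ends cis to C7a (Z). The step needs iodination at the alkene rather than at the aryl–boron carbon or the electron-rich rings, exchange at bromine rather than attack of t-BuLi on boron, and a stereospecific loss of the benzylic iodide; these should be secured by the high nucleophilicity of the borate-activated alkene, the fast Br–Li exchange at −95 °C next to a hindered trisubstituted alkenyl boronate, and the low temperature with prompt addition of methoxide.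

Step 10
Reactants: 19 (1Z,2S,3S)-2-(3,5-dimethoxyphenyl)-4,6-dimethoxy-3-(4-methoxyphenyl)-1-[(4-methoxyphenyl)methylidene]-2,3-dihydro-1H-indene
Product: 20 5-[(1Z,2S,3S)-4,6-dihydroxy-3-(4-hydroxyphenyl)-1-[(4-hydroxyphenyl)methylidene]-2,3-dihydro-1H-inden-2-yl]benzene-1,3-diol
Conditions: BBr3 (excess), CH2Cl2, −78 → 0 °C, dark; MeOH then H2O, 0 °C
Reagents that add atoms: none
Why: Lewis acid-mediated cleavage of the six aryl methyl ethers (BBr3 demethylation), a reaction type that tolerates exocyclic stilbene double bonds in permethylated resveratrol oligomers; low temperature and exclusion of light are meant to prevent acid- or light-induced Z to E equilibration, and no stereocentre is involved.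

**Compound list**

1 | 5,7-dimethoxycoumarin (5,7-dimethoxy-2H-chromen-2-one) | O=C1C=Cc2c(OC)cc(OC)cc2O1 | starting material
2 | (4-methoxyphenyl)boronic acid | COc1ccc(cc1)B(O)O | starting material
3 | (4S)-5,7-dimethoxy-4-(4-methoxyphenyl)-3,4-dihydro-2H-chromen-2-one | O=C1C[C@@H](c2ccc(OC)cc2)c2c(OC)cc(OC)cc2O1 | intermediate
4 | 1-bromo-3,5-dimethoxybenzene | COc1cc(Br)cc(OC)c1 | starting material
5 | lithium enolate of 3, lithium (4S)-5,7-dimethoxy-4-(4-methoxyphenyl)-4H-chromen-2-olate (formed in the flask) | [Li]OC1=C[C@@H](c2ccc(OC)cc2)c2c(OC)cc(OC)cc2O1 | intermediate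
6 | chlorozinc enolate of 3 (formed in the flask, drawn O-bound) | Cl[Zn]OC1=C[C@@H](c2ccc(OC)cc2)c2c(OC)cc(OC)cc2O1 | intermediate
7 | (3S,4S)-3-(3,5-dimethoxyphenyl)-5,7-dimethoxy-4-(4-methoxyphenyl)-3,4-dihydro-2H-chromen-2-one (trans) | O=C1[C@H](c2cc(OC)cc(OC)c2)[C@@H](c2ccc(OC)cc2)c2c(OC)cc(OC)cc2O1 | intermediate
8 | (2S,3S)-2-(3,5-dimethoxyphenyl)-3-(2-hydroxy-4,6-dimethoxyphenyl)-N-methoxy-3-(4-methoxyphenyl)-N-methylpropanamide (phenol amide, formed in the flask) | CON(C)C(=O)[C@H](c1cc(OC)cc(OC)c1)[C@@H](c1ccc(OC)cc1)c1c(OC)cc(OC)cc1O | intermediate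
9 | 2-[(1S,2S)-2-(3,5-dimethoxyphenyl)-3-[methoxy(methyl)amino]-1-(4-methoxyphenyl)-3-oxopropyl]-3,5-dimethoxyphenyl trifluoromethanesulfonate | CON(C)C(=O)[C@H](c1cc(OC)cc(OC)c1)[C@@H](c1ccc(OC)cc1)c1c(OC)cc(OC)cc1OS(=O)(=O)C(F)(F)F | intermediate
10 | (2S,3S)-3-(2-bromo-4,6-dimethoxyphenyl)-2-(3,5-dimethoxyphenyl)-N-methoxy-3-(4-methoxyphenyl)-N-methylpropanamide | CON(C)C(=O)[C@H](c1cc(OC)cc(OC)c1)[C@@H](c1ccc(OC)cc1)c1c(OC)cc(OC)cc1Br | intermediate
11 | (2S,3S)-3-(2-bromo-4,6-dimethoxyphenyl)-2-(3,5-dimethoxyphenyl)-3-(4-methoxyphenyl)propanal | O=C[C@H](c1cc(OC)cc(OC)c1)[C@@H](c1ccc(OC)cc1)c1c(OC)cc(OC)cc1Br | intermediate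
12 | 1-bromo-2-[(1S,2R)-2-(3,5-dimethoxyphenyl)-1-(4-methoxyphenyl)but-3-yn-1-yl]-3,5-dimethoxybenzene | C#C[C@H](c1cc(OC)cc(OC)c1)[C@@H](c1ccc(OC)cc1)c1c(OC)cc(OC)cc1Br | intermediate
13 | 1-iodo-4-methoxybenzene | COc1ccc(I)cc1 | starting material
14 | 1-bromo-2-[(1S,2S)-2-(3,5-dimethoxyphenyl)-1,4-bis(4-methoxyphenyl)but-3-yn-1-yl]-3,5-dimethoxybenzene | COc1ccc(cc1)C#C[C@H](c1cc(OC)cc(OC)c1)[C@@H](c1ccc(OC)cc1)c1c(OC)cc(OC)cc1Br | intermediate
15 | 2-[(1Z,3R,4S)-4-(2-bromo-4,6-dimethoxyphenyl)-3-(3,5-dimethoxyphenyl)-1,4-bis(4-methoxyphenyl)but-1-en-2-yl]-4,4,5,5-tetramethyl-1,3,2-dioxaborolane (boron cis to the vinyl hydrogen) | COc1ccc(/C=C(/B2OC(C)(C)C(C)(C)O2)\[C@H](c2cc(OC)cc(OC)c2)[C@@H](c2ccc(OC)cc2)c2c(OC)cc(OC)cc2Br)cc1 | intermediate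
16 | aryllithium from 15, lithium in place of bromine (formed in the flask) | COc1ccc(/C=C(/B2OC(C)(C)C(C)(C)O2)\[C@H](c2cc(OC)cc(OC)c2)[C@@H](c2ccc(OC)cc2)c2c(OC)cc(OC)cc2[Li])cc1 | intermediate
17 | lithium (2Z,3R,4S)-3-(3,5-dimethoxyphenyl)-5,7-dimethoxy-4-(4-methoxyphenyl)-2-[(4-methoxyphenyl)methylidene]-1,2,3,4-tetrahydro-1-benzoborinin-1-uide, pinacol ester on boron (six-membered cyclic boronate complex, formed in the flask) | [Li+].COc1ccc(/C=C2/[B-]3(OC(C)(C)C(C)(C)O3)c3cc(OC)cc(OC)c3[C@H](c3ccc(OC)cc3)[C@H]2c2cc(OC)cc(OC)c2)cc1 | intermediate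
18 | 2-[(1S,2R,3S)-2-(3,5-dimethoxyphenyl)-1-[(S)-iodo(4-methoxyphenyl)methyl]-4,6-dimethoxy-3-(4-methoxyphenyl)-2,3-dihydro-1H-inden-1-yl]-4,4,5,5-tetramethyl-1,3,2-dioxaborolane (anti adduct, formed in the flask; drawn for migration on the face that leaves boron cis to the C2 aryl group, the other facial isomer would give the same alkene) | COc1ccc(cc1)[C@@H](I)[C@]2(B3OC(C)(C)C(C)(C)O3)c3cc(OC)cc(OC)c3[C@H](c3ccc(OC)cc3)[C@H]2c2cc(OC)cc(OC)c2 | intermediate
19 | (1Z,2S,3S)-2-(3,5-dimethoxyphenyl)-4,6-dimethoxy-3-(4-methoxyphenyl)-1-[(4-methoxyphenyl)methylidene]-2,3-dihydro-1H-indene | COc1ccc(/C=C2\c3cc(OC)cc(OC)c3[C@H](c3ccc(OC)cc3)[C@H]2c2cc(OC)cc(OC)c2)cc1 | intermediate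
20 | 5-[(1Z,2S,3S)-4,6-dihydroxy-3-(4-hydroxyphenyl)-1-[(4-hydroxyphenyl)methylidene]-2,3-dihydro-1H-inden-2-yl]benzene-1,3-diol | Oc1ccc(/C=C2\c3cc(O)cc(O)c3[C@H](c3ccc(O)cc3)[C@H]2c2cc(O)cc(O)c2)cc1 | target

**Step count and risks**

Total step count: 10. Longest linear sequence: 10 steps (from 1).

Steps most likely to fail:

1. Step 9 (proposed new method). Possible failures are attack of t-BuLi on boron instead of Br–Li exchange, iodination at the aryl–boron carbon (loss of the ring closure), or ionisation of the benzylic iodide with non-stereospecific deboronation (erosion of the Z geometry). The fallback uses known chemistry and sets out from terminal alkyne 12, returning at 19. With Pd(PPh3)4, boronic acid 2 and Cs2CO3 in toluene/EtOH/H2O at 90 °C, zerovalent palladium should insert into the C–Br bond, the arylpalladium should add syn across the terminal alkyne in a 5-exo-dig carbopalladation, and the resulting alkenylpalladium (palladium cis to C7a) should undergo Suzuki coupling with retention, which again places the 4-methoxyphenyl group cis to C7a. This fallback makes no new compound (F0).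

2. Step 2. The aryl ester enolate may fragment to a ketene and phenoxide or self-condense faster than it transmetalates to palladium, and over-arylation or incomplete trans equilibration is possible. The fallback sets out from 3 and returns at 7 and replaces the cross-coupling by a metal-free arylation with an electrophilic aryl source. Lithium enolate 5 (LiN(SiMe3)2, THF, −78 °C) would be treated at −78 °C → rt with (3,5-dimethoxyphenyl)(2,4,6-trimethoxyphenyl)iodonium 4-methylbenzenesulfonate F1 (prepared from 1-iodo-3,5-dimethoxybenzene, mCPBA, TsOH and 1,3,5-trimethoxybenzene). Ligand coupling at iodine should transfer the less electron-rich 3,5-dimethoxyphenyl group anti to the C4 aryl group, and DBU equilibration would again secure the trans lactone.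

3. Step 4. Oxidative addition and C–Br reductive elimination may be slow at the hindered triflate, so that triflate hydrolysis or base-induced epimerisation at C2 competes at 130 °C. The fallback sets out from 9 and returns at 10 in two stages through the boronic ester. Miyaura borylation (PdCl2(dppf), B2pin2, KOAc, 1,4-dioxane, 90 °C) would give (2S,3S)-3-[2,4-dimethoxy-6-(4,4,5,5-tetramethyl-1,3,2-dioxaborolan-2-yl)phenyl]-2-(3,5-dimethoxyphenyl)-N-methoxy-3-(4-methoxyphenyl)-N-methylpropanamide F2. Copper-mediated bromodeboronation (CuBr2, MeOH/H2O, 80 °C, monitored to avoid ring bromination) would then give 10.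

**Further compounds**

F0 | step 9 | none | none
F1 | step 2 | (3,5-dimethoxyphenyl)(2,4,6-trimethoxyphenyl)iodonium 4-methylbenzenesulfonate | COc1cc(OC)cc([I+]c2c(OC)cc(OC)cc2OC)c1.Cc1ccc(cc1)S(=O)(=O)[O-]
F2 | step 4 | (2S,3S)-3-[2,4-dimethoxy-6-(4,4,5,5-tetramethyl-1,3,2-dioxaborolan-2-yl)phenyl]-2-(3,5-dimethoxyphenyl)-N-methoxy-3-(4-methoxyphenyl)-N-methylpropanamide | CON(C)C(=O)[C@H](c1cc(OC)cc(OC)c1)[C@@H](c1ccc(OC)cc1)c1c(OC)cc(OC)cc1B1OC(C)(C)C(C)(C)O1
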